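Cuts: first the two acyl–oxygen bonds to (R)-danshensu. Then, with a second carboxyl restored on C2, the ring bond C1–C2. Last the chain bond C3–C4, which leaves one aldehyde (used twice), diallyl malonate and N-acetylglycine.
Enabling feature: ring carbon C1 holds only H, an ester carbonyl and the benzylic ring carbon C4, so C4–C1–CO2R is a 3-aryl-2-oxypropanoate unit. An oxygen leaving group on C1 is therefore alpha to that ester, and C2, reached over C4 and C3, can be a malonate carbon.
Forward: an arylpyruvate and an arylidenemalonate are joined at C3–C4. The C1 ketone becomes carbinol and then triflate, and the C2 sodium malonate closes the cyclobutane, the only ring built. Loss of one C2 carboxyl, double esterification and one global hydrogenolysis follow.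
Stereochemistry: C3 comes from a chiral Lewis acid (step 5); C4 and the C1 carbinol from one dynamic kinetic transfer hydrogenation (step 6); ring C1 from SN2 inversion, which writes the strained cis C1-ester/C4-aryl pair (step 8); C2 from kinetic protonation anti to the C3 aryl (step 10); the side-chain centres from (R)-danshensu.

Key step: step 8

Conventions: C1–C4 are the ring carbons of the target in every compound, open-chain ones included. C1 and C2 bear carboxyl groups, C3 and C4 bear aryl groups, and C4 is bonded to C1. In the butane-1,1,4-tricarboxylates the locants 1, 2, 3, 4 are ring C2, C3, C4, C1. In the cyclobutane-1,1,2-tricarboxylates the locants 1, 2, 3, 4 are ring C2, C1, C4, C3.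
Assumption: the sense of induction of the catalyst in step 5 is assigned by analogy; the antipodal ligand is used should the opposite sense be found. In step 6 the ligand enantiomer is chosen to deliver the (R)-carbinol.

Step 1
Reactants: 1 3,4-bis(benzyloxy)benzaldehyde; 2 N-acetylglycine
Product: 4 (Z)-4-[3,4-bis(benzyloxy)benzylidene]-2-methyl-1,3-oxazol-5(4H)-one, via 2-methyl-1,3-oxazol-5(4H)-one 3 (not isolated)
Conditions: NaOAc, Ac2O, 110 °C
Reagents that add atoms: none
Why: Erlenmeyer–Plöchl azlactone synthesis, in which Ac2O cyclodehydrates 2 to 3 and the acidic ring CH2 of 3 condenses with the aldehyde to the thermodynamically preferred Z alkene; no stereocentre is formed.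

Step 2
Reactants: 4 (Z)-4-[3,4-bis(benzyloxy)benzylidene]-2-methyl-1,3-oxazol-5(4H)-one
Product: 6 3-[3,4-bis(benzyloxy)phenyl]-2-oxopropanoic acid, via sodium acetamidocinnamate 5 (not isolated)
Conditions: 10% aq NaOH, reflux, N2; then 6 M HCl, 0 °C
Reagents that add atoms: water, O; sodium hydroxide, [Na+].[OH-]
Why: Alkaline azlactone hydrolysis, in which hydroxide opens the ring to enamide 5 and cleaves the amide, and the freed enamine hydrolyses to the alpha-keto acid under conditions that benzyl aryl ethers tolerate; no stereocentre is formed.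

Step 3
Reactants: 6 3-[3,4-bis(benzyloxy)phenyl]-2-oxopropanoic acid
Product: 7 allyl 3-[3,4-bis(benzyloxy)phenyl]-2-oxopropanoate
Conditions: allyl bromide, KHCO3, DMF, 20 °C
Reagents that add atoms: allyl bromide, C=CCBr
Why: SN2 O-alkylation of the carboxylate; KHCO3 ionises only the acid, so the enol oxygen and the benzylic carbon stay unalkylated, and the allyl ester can later be removed without acid, hydroxide or hydrogen.

Step 4
Reactants: 1 3,4-bis(benzyloxy)benzaldehyde; 8 diallyl malonate
Product: 9 diallyl 2-[3,4-bis(benzyloxy)benzylidene]malonate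
Conditions: piperidine (10 mol %), AcOH (10 mol %), toluene, reflux, Dean–Stark
Reagents that add atoms: none
Why: Knoevenagel condensation driven by azeotropic removal of water; the two ester groups are identical, so no alkene isomers arise.

Step 5
Reactants: 7 allyl 3-[3,4-bis(benzyloxy)phenyl]-2-oxopropanoate; 9 diallyl 2-[3,4-bis(benzyloxy)benzylidene]malonate
Product: 10 triallyl (2R)-2,3-bis[3,4-bis(benzyloxy)phenyl]-4-oxobutane-1,1,4-tricarboxylate (C3 is R; C4 is an equilibrating epimer pair)
Conditions: Sc(OTf)3 (10 mol %), N,N'-dioxide ligand from (S)-pipecolic acid and 2,6-diisopropylaniline with a propane-1,3-diyl linker (10 mol %), iPr2NEt (10 mol %), 4 Å MS, CH2Cl2 (1 M), 30 °C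
Reagents that add atoms: none
Why: Proposed new method: the trivalent scandium complex should bind both ester carbonyls of 9 in a six-membered chelate, which lowers the LUMO and shields the Re face of C3, while the amine turns the acidic, strongly enolised keto ester 7 into its ammonium enolate, which attacks the open Si face through C4 and sets C3 as R; C4 is formed too but stays labile (benzylic and alpha to the ketone) and is left to step 6; the closest known reaction types are chiral-Lewis-acid-catalysed additions of indoles, enamides and enolsilanes to chelated arylidenemalonates and metal-catalysed asymmetric Michael additions of alpha-keto esters to nitroalkenes, but this donor–acceptor pair has not been described.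

Step 6
Reactants: 10 triallyl (2R)-2,3-bis[3,4-bis(benzyloxy)phenyl]-4-oxobutane-1,1,4-tricarboxylate
Product: 11 triallyl (2R,3S,4R)-2,3-bis[3,4-bis(benzyloxy)phenyl]-4-hydroxybutane-1,1,4-tricarboxylate
Conditions: RuCl(TsDPEN)(p-cymene) (2 mol %, the enantiomer that gives 11), HCO2H/Et3N (5:2), DMF, 25 °C
Reagents that add atoms: none
Why: Noyori–Ikariya transfer hydrogenation run as a dynamic kinetic resolution, a reaction type established for beta-aryl alpha-keto esters, in which C4 epimerises through the enol, the catalyst reduces the (4S)-ketone faster and delivers hydride to one carbonyl face, giving the (R)-carbinol anti to the C4 aryl while C3 is untouched and the poorly nucleophilic alpha-ester hydroxyl resists lactonisation onto the malonate.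

Step 7
Reactants: 11 triallyl (2R,3S,4R)-2,3-bis[3,4-bis(benzyloxy)phenyl]-4-hydroxybutane-1,1,4-tricarboxylate
Product: 12 triallyl (2R,3S,4R)-2,3-bis[3,4-bis(benzyloxy)phenyl]-4-[(trifluoromethanesulfonyl)oxy]butane-1,1,4-tricarboxylate
Conditions: Tf2O, 2,6-lutidine, CH2Cl2, −78 °C; cold aqueous wash, used at once
Reagents that add atoms: trifluoromethanesulfonic anhydride, O=S(=O)(OS(=O)(=O)C(F)(F)F)C(F)(F)F
Why: O-sulfonylation breaks no bond to C1, so the configuration is retained, and the hindered weak base at −78 °C neither eliminates nor deprotonates the malonate; alpha-triflyloxy esters are an isolable compound class.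

Step 8
Reactants: 12 triallyl (2R,3S,4R)-2,3-bis[3,4-bis(benzyloxy)phenyl]-4-[(trifluoromethanesulfonyl)oxy]butane-1,1,4-tricarboxylate
Product: 14 triallyl (2R,3R,4S)-3,4-bis[3,4-bis(benzyloxy)phenyl]cyclobutane-1,1,2-tricarboxylate, via sodium malonate enolate 13 (not isolated)
Conditions: NaH (1.05 equiv), THF (0.01 M), −20 to 0 °C
Reagents that add atoms: none
Why: NaH removes only the C2–H of the malonate, the most acidic proton, and the chelated sodium enolate 13 attacks C1 through carbon from the side opposite the C1–O bond and expels triflate in an intramolecular SN2 reaction. The closest known reaction types are the closure of (3-halopropyl)malonates to cyclobutane-1,1-diesters and the invertive alkylation of sodium malonates with alpha-triflyloxy esters. The cyclobutane closes in the 4-exo-tet mode, helped by the conformer with anti aryl groups, which already holds C1 and C2 gauche. The one new stereocentre, ring C1, is fixed by inversion of the (R)-carbinol centre set in step 6, which places the C1 ester cis to the C4 aryl, while C3 and C4 are only carried over. The step needs C-alkylation with inversion over loss of triflic acid toward the benzylic C4–H, over Grob-type cleavage of C3–C4 into a cinnamate and the arylidenemalonate, and over O-alkylation to a six-membered ketene acetal. The adjacent ester accelerates substitution and suppresses ionisation at C1, no dissolved base stronger than the malonate anion is present at low temperature and high dilution, and sodium chelation turns both enolate oxygens away from the chain so that only carbon can reach C1.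

Step 9
Reactants: 14 triallyl (2R,3R,4S)-3,4-bis[3,4-bis(benzyloxy)phenyl]cyclobutane-1,1,2-tricarboxylate
Product: 15 (2R,3R,4S)-3,4-bis[3,4-bis(benzyloxy)phenyl]cyclobutane-1,1,2-tricarboxylic acid
Conditions: Pd(PPh3)4 (5 mol %), morpholine, THF, 20 °C; cold dilute HCl wash
Reagents that add atoms: none
Why: Tsuji–Trost deallylation, in which zerovalent palladium ionises the three allyl esters and morpholine captures the allyl units; this near-neutral method is chosen because the 2-aryl-1,1-diester (donor–acceptor) cyclobutane would not survive strong acid and C1 would not survive hydroxide.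

Step 10
Reactants: 15 (2R,3R,4S)-3,4-bis[3,4-bis(benzyloxy)phenyl]cyclobutane-1,1,2-tricarboxylic acid
Product: 17 (1R,2R,3R,4R)-3,4-bis[3,4-bis(benzyloxy)phenyl]cyclobutane-1,2-dicarboxylic acid, via C2 enediol 16 (not isolated)
Conditions: Cu2O (10 mol %), MeCN, 80 °C
Reagents that add atoms: none
Why: Decarboxylation of a malonic acid catalysed by monovalent copper, far below the purely thermal range; C2 is set by kinetic ketonisation of 16 on the face anti to the adjacent C3 aryl, which is also the face of the small C1 carboxyl group that can hold the copper and relay the proton, so the surviving carboxyl should end cis to the C3 aryl and trans to the C1 carboxyl.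

Step 11
Reactants: 18 (R)-danshensu, (2R)-3-(3,4-dihydroxyphenyl)-2-hydroxypropanoic acid
Product: 19 benzyl (2R)-3-[3,4-bis(benzyloxy)phenyl]-2-hydroxypropanoate
Conditions: BnBr (3.3 equiv), K2CO3, DMF, 20 °C, Ar
Reagents that add atoms: benzyl bromide, BrCc1ccccc1
Why: Williamson and carboxylate alkylation; K2CO3 ionises only the two phenols and the acid, so the secondary hydroxyl stays free and the stereocentre is not touched.

Step 12
Reactants: 17 (1R,2R,3R,4R)-3,4-bis[3,4-bis(benzyloxy)phenyl]cyclobutane-1,2-dicarboxylic acid; 19 benzyl (2R)-3-[3,4-bis(benzyloxy)phenyl]-2-hydroxypropanoate (2.4 equiv)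
Product: 20 bis{(2R)-1-(benzyloxy)-3-[3,4-bis(benzyloxy)phenyl]-1-oxopropan-2-yl} (1R,2R,3R,4R)-3,4-bis[3,4-bis(benzyloxy)phenyl]cyclobutane-1,2-dicarboxylate
Conditions: DIC (2.6 equiv), DMAP (0.2 equiv), CH2Cl2, 0 to 20 °C
Reagents that add atoms: none
Why: Steglich esterification; the trans-diacid cannot divert into a cyclic anhydride, the ring alpha-hydrogens are poorly acidic because an exocyclic enolate adds strain to the four-membered ring, and the C–O bond of 19 is not broken, so C1, C2 and both (R) side-chain centres are retained.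

Step 13
Reactants: 20 bis{(2R)-1-(benzyloxy)-3-[3,4-bis(benzyloxy)phenyl]-1-oxopropan-2-yl} (1R,2R,3R,4R)-3,4-bis[3,4-bis(benzyloxy)phenyl]cyclobutane-1,2-dicarboxylate
Product: 21 CNP0163929.1, (2R,2'R)-2,2'-{[(1R,2R,3R,4R)-3,4-bis(3,4-dihydroxyphenyl)cyclobutane-1,2-dicarbonyl]bis(oxy)}bis[3-(3,4-dihydroxyphenyl)propanoic acid]
Conditions: H2 (1 atm), 10% Pd/C, THF/MeOH (1:1), 20 °C
Reagents that add atoms: none
Why: Catalytic hydrogenolysis of eight benzyl aryl ethers and two benzyl esters under neutral conditions; no stereocentre is epimerisable there, the acyloxy carbons are homobenzylic and therefore inert, and arylcyclobutanes withstand 1 atm of hydrogen at room temperature.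

Compound list
1 | 3,4-bis(benzyloxy)benzaldehyde | O=Cc1ccc(OCc2ccccc2)c(OCc2ccccc2)c1 | starting material
2 | N-acetylglycine | CC(=O)NCC(=O)O | starting material
3 | 2-methyl-1,3-oxazol-5(4H)-one | CC1=NCC(=O)O1 | intermediate
4 | (Z)-4-[3,4-bis(benzyloxy)benzylidene]-2-methyl-1,3-oxazol-5(4H)-one | CC1=N/C(=C\c2ccc(OCc3ccccc3)c(OCc3ccccc3)c2)C(=O)O1 | intermediate
5 | sodium (Z)-2-acetamido-3-[3,4-bis(benzyloxy)phenyl]acrylate (sodium acetamidocinnamate) | CC(=O)N/C(=C\c1ccc(OCc2ccccc2)c(OCc2ccccc2)c1)C(=O)[O-].[Na+] | intermediate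
6 | 3-[3,4-bis(benzyloxy)phenyl]-2-oxopropanoic acid | O=C(O)C(=O)Cc1ccc(OCc2ccccc2)c(OCc2ccccc2)c1 | intermediate
7 | allyl 3-[3,4-bis(benzyloxy)phenyl]-2-oxopropanoate | C=CCOC(=O)C(=O)Cc1ccc(OCc2ccccc2)c(OCc2ccccc2)c1 | intermediate
8 | diallyl malonate | C=CCOC(=O)CC(=O)OCC=C | starting material
9 | diallyl 2-[3,4-bis(benzyloxy)benzylidene]malonate | C=CCOC(=O)C(=Cc1ccc(OCc2ccccc2)c(OCc2ccccc2)c1)C(=O)OCC=C | intermediate
10 | triallyl (2R)-2,3-bis[3,4-bis(benzyloxy)phenyl]-4-oxobutane-1,1,4-tricarboxylate, C4 labile and left undefined | C=CCOC(=O)C(=O)C(c1ccc(OCc2ccccc2)c(OCc2ccccc2)c1)[C@@H](c1ccc(OCc2ccccc2)c(OCc2ccccc2)c1)C(C(=O)OCC=C)C(=O)OCC=C | intermediate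
11 | triallyl (2R,3S,4R)-2,3-bis[3,4-bis(benzyloxy)phenyl]-4-hydroxybutane-1,1,4-tricarboxylate | C=CCOC(=O)[C@H](O)[C@H](c1ccc(OCc2ccccc2)c(OCc2ccccc2)c1)[C@@H](c1ccc(OCc2ccccc2)c(OCc2ccccc2)c1)C(C(=O)OCC=C)C(=O)OCC=C | intermediate
12 | triallyl (2R,3S,4R)-2,3-bis[3,4-bis(benzyloxy)phenyl]-4-[(trifluoromethanesulfonyl)oxy]butane-1,1,4-tricarboxylate | C=CCOC(=O)[C@H](OS(=O)(=O)C(F)(F)F)[C@H](c1ccc(OCc2ccccc2)c(OCc2ccccc2)c1)[C@@H](c1ccc(OCc2ccccc2)c(OCc2ccccc2)c1)C(C(=O)OCC=C)C(=O)OCC=C | intermediate
13 | sodium malonate enolate of 12 | [Na+].C=CCOC(=O)[C@H](OS(=O)(=O)C(F)(F)F)[C@H](c1ccc(OCc2ccccc2)c(OCc2ccccc2)c1)[C@@H](c1ccc(OCc2ccccc2)c(OCc2ccccc2)c1)[C-](C(=O)OCC=C)C(=O)OCC=C | intermediate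
14 | triallyl (2R,3R,4S)-3,4-bis[3,4-bis(benzyloxy)phenyl]cyclobutane-1,1,2-tricarboxylate | C=CCOC(=O)[C@H]1C(C(=O)OCC=C)(C(=O)OCC=C)[C@H](c2ccc(OCc3ccccc3)c(OCc3ccccc3)c2)[C@H]1c1ccc(OCc2ccccc2)c(OCc2ccccc2)c1 | intermediate
15 | (2R,3R,4S)-3,4-bis[3,4-bis(benzyloxy)phenyl]cyclobutane-1,1,2-tricarboxylic acid | O=C(O)[C@H]1C(C(=O)O)(C(=O)O)[C@H](c2ccc(OCc3ccccc3)c(OCc3ccccc3)c2)[C@H]1c1ccc(OCc2ccccc2)c(OCc2ccccc2)c1 | intermediate
16 | (1R,3S,4R)-3,4-bis[3,4-bis(benzyloxy)phenyl]-2-(dihydroxymethylidene)cyclobutane-1-carboxylic acid (C2 enediol) | OC(O)=C1[C@H](C(=O)O)[C@H](c2ccc(OCc3ccccc3)c(OCc3ccccc3)c2)[C@H]1c1ccc(OCc2ccccc2)c(OCc2ccccc2)c1 | intermediate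
17 | (1R,2R,3R,4R)-3,4-bis[3,4-bis(benzyloxy)phenyl]cyclobutane-1,2-dicarboxylic acid | O=C(O)[C@H]1[C@H](C(=O)O)[C@H](c2ccc(OCc3ccccc3)c(OCc3ccccc3)c2)[C@H]1c1ccc(OCc2ccccc2)c(OCc2ccccc2)c1 | intermediate
18 | (R)-danshensu, (2R)-3-(3,4-dihydroxyphenyl)-2-hydroxypropanoic acid | O[C@H](Cc1ccc(O)c(O)c1)C(=O)O | starting material
19 | benzyl (2R)-3-[3,4-bis(benzyloxy)phenyl]-2-hydroxypropanoate | O[C@H](Cc1ccc(OCc2ccccc2)c(OCc2ccccc2)c1)C(=O)OCc1ccccc1 | intermediate
20 | bis{(2R)-1-(benzyloxy)-3-[3,4-bis(benzyloxy)phenyl]-1-oxopropan-2-yl} (1R,2R,3R,4R)-3,4-bis[3,4-bis(benzyloxy)phenyl]cyclobutane-1,2-dicarboxylate | O=C(O[C@H](Cc1ccc(OCc2ccccc2)c(OCc2ccccc2)c1)C(=O)OCc1ccccc1)[C@H]1[C@H](C(=O)O[C@H](Cc2ccc(OCc3ccccc3)c(OCc3ccccc3)c2)C(=O)OCc2ccccc2)[C@H](c2ccc(OCc3ccccc3)c(OCc3ccccc3)c2)[C@H]1c1ccc(OCc2ccccc2)c(OCc2ccccc2)c1 | intermediate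
21 | CNP0163929.1 | O=C(O[C@H](Cc1ccc(O)c(O)c1)C(=O)O)[C@H]1[C@H](C(=O)O[C@H](Cc2ccc(O)c(O)c2)C(=O)O)[C@H](c2ccc(O)c(O)c2)[C@H]1c1ccc(O)c(O)c1 | target

Total step count: 13. Longest linear sequence: 11 steps (1, 2, 3, 5, 6, 7, 8, 9, 10, 12, 13) from 3,4-bis(benzyloxy)benzaldehyde.

Steps most likely to fail

Step 5. The addition to an electron-rich arylidenemalonate may be slow and reversible. The chelating keto ester may displace the acceptor from scandium. Facial selectivity at C3 may be poor. The fallback sets out from 7 and 9 and comes back at 11. A DBU-catalysed Michael addition in concentrated toluene, the classical reaction of enolisable carbon acids with arylidenemalonates, gives the stereorandom keto triester F1. The transfer hydrogenation of step 6 controls C4 and C1 independently of C3. It therefore turns the two C3 antipodes into two diastereomeric (1R,4S) carbinols, 11 and the (3S)-configured carbinol F2, which are separated by chromatography. Half of the material is given up, but the absolute configuration then rests only on established transfer hydrogenation.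

Step 8. Triflic acid may be lost toward the benzylic C4–H. The chain may fragment at C3–C4 in the Grob sense. A malonate ester carbonyl may displace the triflate before the base has acted. The fallback sets out from 11 and comes back at 14, and it makes no discrete sulfonate and uses no external base. It is a Mitsunobu–Tsunoda cyclodehydration with cyanomethylenetributylphosphorane (Bu3P=CHCN) in toluene at 80 °C. The reagent activates the hydroxyl as an alkoxyphosphonium ion and takes the malonate proton in the same event. Carbon then displaces tributylphosphine oxide from C1 with the same inversion. No compound outside the list is made (F0).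

Step 10. Facial selectivity in the ketonisation of the C2 enediol may be poor. The free acid may open the C2–C3 bond of the donor–acceptor ring at 80 °C. The two cis carboxyl groups may form an anhydride that steers C2 to the wrong epimer. The fallback sets out from 14 and comes back at 17, and it replaces the stereoselective protonation by a stereospecific exchange of carbon for hydrogen.
- iBu2AlH (1 equiv, CH2Cl2, −78 °C) should attack the more electrophilic geminal ester pair. Within that pair it should take the ester turned away from the C3 aryl, giving the formyl diester F3.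
- Tsuji–Wilkinson decarbonylation with RhCl(PPh3)3 (1 equiv, toluene, reflux), which proceeds with retention at the migrating carbon, gives the diallyl diester F4.
- The conditions of step 9 then release 17.

Further compounds
F1 | step 5 | triallyl 2,3-bis[3,4-bis(benzyloxy)phenyl]-4-oxobutane-1,1,4-tricarboxylate, racemic at C3 and epimeric at C4 | C=CCOC(=O)C(=O)C(c1ccc(OCc2ccccc2)c(OCc2ccccc2)c1)C(c1ccc(OCc2ccccc2)c(OCc2ccccc2)c1)C(C(=O)OCC=C)C(=O)OCC=C
F2 | step 5 | triallyl (2S,3S,4R)-2,3-bis[3,4-bis(benzyloxy)phenyl]-4-hydroxybutane-1,1,4-tricarboxylate | C=CCOC(=O)[C@H](O)[C@H](c1ccc(OCc2ccccc2)c(OCc2ccccc2)c1)[C@H](c1ccc(OCc2ccccc2)c(OCc2ccccc2)c1)C(C(=O)OCC=C)C(=O)OCC=C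
F0 | step 8 | none | none
F3 | step 10 | diallyl (1R,2R,3R,4S)-3,4-bis[3,4-bis(benzyloxy)phenyl]-1-formylcyclobutane-1,2-dicarboxylate | C=CCOC(=O)[C@H]1[C@](C=O)(C(=O)OCC=C)[C@H](c2ccc(OCc3ccccc3)c(OCc3ccccc3)c2)[C@H]1c1ccc(OCc2ccccc2)c(OCc2ccccc2)c1
F4 | step 10 | diallyl (1R,2R,3R,4R)-3,4-bis[3,4-bis(benzyloxy)phenyl]cyclobutane-1,2-dicarboxylate | C=CCOC(=O)[C@H]1[C@H](C(=O)OCC=C)[C@H](c2ccc(OCc3ccccc3)c(OCc3ccccc3)c2)[C@H]1c1ccc(OCc2ccccc2)c(OCc2ccccc2)c1
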